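**Early times.** Early in the delta run, target and substrate add up to the charge within the scatter: delta holds 3.4% and 96.3% after 1.50 h. Late in the zeta run they don't: zeta holds 51.5% and 11.4% after 25.0 h. I read this as a side step taking one substrate and one target, while target is made at a rate proportional to substrate and catalyst. Substrate then cancels from the selectivity factor, the target gained per substrate lost. It equals (1 − u)/(1 + u), where u is target concentration over the ceiling, the concentration at which loss matches making.

| setting | delta | zeta | Friday's | Monday's | Tuesday's | Saturday's |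
|---|---|---|---|---|---|---|
| substrate | 0.22 M | 0.31 M | 0.25 M | 0.40 M | 0.40 M | 0.25 M |
| free catalyst | 2 mM | 2 mM | 2.0 mM | 2.0 mM | 2.0 mM | 2.0 mM |
| temperature | −5 °C | 8 °C | 15 °C | 15 °C | 0 °C | 0 °C |
| remark | run made earlier | run made earlier |  |  |  |  |
| time |  |  | 25 h | 25 h | 25 h | 25 h |

| run | time / h | target / % | substrate / % |
|---|---|---|---|
| delta | 1.50 | 3.4 | 96.3 |
| delta | 5.00 | 10.7 | 88.9 |
| delta | 8.00 | 15.7 | 81.5 |
| delta | 15.0 | 27.1 | 68.3 |
| delta | 20.0 | 34.9 | 60.3 |
| delta | 25.0 | 41.1 | 51.6 |
| zeta | 1.50 | 8.2 | 90.8 |
| zeta | 5.00 | 22.3 | 69.4 |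
| zeta | 8.00 | 32.1 | 55.3 |
| zeta | 15.0 | 43.3 | 29.2 |
| zeta | 20.0 | 47.8 | 17.4 |
| zeta | 25.0 | 51.5 | 11.4 |

(standard deviation of a reading: 0.5 percentage points)

* all flasks from highest to lowest amount of target, in percent of the substrate charged, at 25 h (Friday's / Monday's / Tuesday's / Saturday's)
* the amount of target, in percent of the substrate charged of the flask you put first, at 25 h
* the amount of target, in percent of the substrate charged of the flask you put last, at 25 h



**The ceiling.** Between 5.00 h and 25.0 h, zeta gains 0.503 target per substrate lost. Taking the mean of its two target readings, I get a ceiling of 0.346 M. Delta gives 0.815 and 0.559 M. Running the logarithm straight through temperature, I reach 0.268 M at 15 °C, the warm ceiling, where loss matches making, and 0.465 M at 0 °C.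

**Turned round.** For Saturday's to lead Friday's, its higher ceiling must outweigh its unspent substrate. I treat substrate decay as pseudo-first-order and interpolate the last readings of delta and zeta, which leaves 1.63% substrate in the warm flasks and 35.2% in the cold ones. Integrating the selectivity gives Friday's 54.5% and Saturday's 48.9%, so Saturday's stands 5.6 percentage points short. My Monday's 43.7% and Tuesday's 43.1% are too close for me to part.

**The forecast.** It parts them: Friday's > Saturday's > Tuesday's > Monday's, with 49.5% and 39%, noting “Friday and Saturday are nearly tied.”

**The flask.** It gives Friday's > Saturday's > Tuesday's > Monday's, with 51.3% and 40.0%.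

    catalyst intermediate → free catalyst + target (k = 0.400 min⁻¹, Ea = 75.0 kJ mol⁻¹)
    substrate + target → side product (k = 0.00130 M⁻¹ min⁻¹, Ea = 79.0 kJ mol⁻¹)
    substrate + free catalyst → catalyst intermediate (k = 0.340 M⁻¹ min⁻¹, Ea = 45.0 kJ mol⁻¹)
    (constants at 0 °C)

In Monday's, half of the release of target from catalyst intermediate up to 25.0 h was done by 4.44 h and half of the side-product step up to then by 6.59 h, with free catalyst at 97.6% at 12.5 h. In Monday's, substrate stood at 1.34% at 25.0 h, when target was 59.8% of my warm ceiling. For a neighbour of Monday's charged with 0.68 M, my warm ceiling gives 31.8% target, and that flask holds 27.8%.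

The earlier runs and the new flask are simulated with made-up constants; scatter was added.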